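**Retrosynthetic overview**

1. Feature: in the ten-membered ring the C6 carbinol carbon and the C10 olefin carbon are 1,5-related through C7–C8–C9. A C6–C10 bond would give a cyclopentane (C6–C10, holding the C7 isopropyl and C8 oxygen centres) fused to a cycloheptene (C10, C1–C6, holding C4=C5), so the C6 oxygen and the Z C1=C10 olefin are the two ends of a Grob fragmentation.
2. Target ⇐ C6–OH-directed epoxidation of C4=C5 ⇐ enantioselective reduction of the C6 enone ⇐ C8 aroylation ⇐ (Z,Z)-cyclodecadienone carrying C8–OTBS.
3. Cyclodecadienone ⇐ Grob fragmentation of the cis-fused hydroazulenol C1 mesylate (cleaves C6–C10; the ten-membered ring is formed last, by ring opening).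
4. Hydroazulenol ⇐ Nozaki–Hiyama–Kishi closure of the seven-membered ring (C5–C6) ⇐ reductive aldol (C10–C1) of an α-methylene cyclopentanone with (Z)-5-iodo-4-methylpent-4-enal, made from propargyl alcohol.
5. Cyclopentanone ⇐ (S)-4-silyloxycyclopentenone by acetone aldol/dehydration, hydrogenation anti to the silyloxy group (cis C7/C8) and α-methylenation. Ring order: five-membered (bought), seven-membered, ten-membered.

Key step: step 12

Remark on the chemistry: C1–C10 are the germacrane positions of the target ring and are used for every intermediate; TBS is tert-butyldimethylsilyl. C7 and C8 of the target correspond to a cis-1,2-disubstituted cyclopentane, which alkylation of a cyclopentenone enolate anti to the silyloxy group would not give, so the isopropyl group enters as an isopropylidene and C7–H is set by hydrogenation.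

**Route**

Step 1
Reactants: 1 (S)-4-(tert-butyldimethylsilyloxy)cyclopent-2-en-1-one
Product: 3 (4R,5R)-4-(TBS-oxy)-5-(2-hydroxypropan-2-yl)cyclopent-2-en-1-one (side chain trans to OTBS), via lithium dienolate 2 (not isolated)
Conditions: LiN(i-Pr)2, THF, −78 °C; acetone, −78 °C; aq. NH4Cl
Reagents that add atoms: acetone, CC(C)=O
Why: Directed aldol addition: kinetic α′-deprotonation gives the cross-conjugated lithium enolate (β-loss of silyloxide from it would lead to an antiaromatic cyclopentadienone and is slow at −78 °C), which adds to acetone anti to the silyloxy group; the new C7 centre is erased again in step 2.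

Step 2
Reactants: 3
Product: 5 (R)-4-(TBS-oxy)-5-(propan-2-ylidene)cyclopent-2-en-1-one, via tertiary mesylate 4 (not isolated)
Conditions: MsCl, Et3N, DMAP (cat.), CH2Cl2, 0 °C to rt
Reagents that add atoms: none
Why: Aldol dehydration: sulfene-type mesylation of the tertiary hydroxyl and E1cB elimination through the ketone enolate give the conjugated isopropylidene, C7 becoming trigonal.

Step 3
Reactants: 5
Product: 7 (2R,3R)-3-(TBS-oxy)-2-(propan-2-yl)cyclopentan-1-one (isopropyl cis to OTBS), via exocyclic enone 6 (not isolated)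
Conditions: H2 (1 atm), Pd/C, EtOAc, rt
Reagents that add atoms: none
Why: Heterogeneous catalytic hydrogenation: the ring olefin is saturated first, then hydrogen is delivered to the tetrasubstituted exocyclic olefin from the face opposite the silyloxy group (pushed pseudo-axial by allylic strain with the isopropylidene methyl), so C7–H enters trans to the C8 oxygen and the isopropyl group ends cis to it.

Step 4
Reactants: 7
Product: 11 (2R,3R)-3-(TBS-oxy)-5-methylidene-2-(propan-2-yl)cyclopentan-1-one, via lithium enolate 8 (not isolated), via Mannich base 9 (not isolated), via ammonium iodide 10 (not isolated)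
Conditions: LiN(i-Pr)2, THF, −78 °C; CH2=NMe2+ I−, −78 °C to rt; MeI, Et2O, rt; aq. NaHCO3, CH2Cl2, rt
Reagents that add atoms: N,N-dimethylmethyleneiminium iodide (Eschenmoser's salt), C=[N+](C)C.[I-]
Why: α-Methylenation through a Mannich reaction: irreversible kinetic deprotonation takes the unhindered C10 methylene and not the C7 methine, and quaternisation followed by bicarbonate-induced E1cB loss of trimethylamine gives the exocyclic enone without exposing the cis C7 centre to strong base.

Step 5
Reactants: 12 propargyl alcohol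
Product: 14 (Z)-3-iodo-2-methylprop-2-en-1-ol, via oxamagnesacycle 13 (not isolated)
Conditions: MeMgBr (2.2 equiv), CuI (10 mol%), THF/Et2O, −10 °C to rt; I2, −30 °C to 0 °C
Reagents that add atoms: methylmagnesium bromide, C[Mg]Br; iodine, II
Why: Copper-catalysed anti carbomagnesiation of the propargylic alkoxide gives a five-membered chelate with magnesium cis to CH2O, and iodinolysis with retention should give the Z alkenyl iodide only.

Step 6
Reactants: 14
Product: 15 (Z)-3-bromo-1-iodo-2-methylprop-1-ene
Conditions: CBr4, PPh3, CH2Cl2, 0 °C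
Reagents that add atoms: carbon tetrabromide, BrC(Br)(Br)Br
Why: Appel reaction: SN2 bromination of the primary allylic alcohol that leaves the alkenyl iodide and its geometry untouched.

Step 7
Reactants: 15
Product: 16 (Z)-5-iodo-4-methylpent-4-enenitrile
Conditions: MeCN (3 equiv), LiN(i-Pr)2 (3 equiv), THF, −78 °C; then 15, −78 °C to −40 °C
Reagents that add atoms: acetonitrile, CC#N
Why: SN2 alkylation of lithioacetonitrile at the CH2 terminus of the allylic bromide adds C1 and C2, the excess of nucleophile limiting double alkylation.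

Step 8
Reactants: 16
Product: 18 (Z)-5-iodo-4-methylpent-4-enal, via iminoalane 17 (not isolated)
Conditions: i-Bu2AlH (1.1 equiv), CH2Cl2, −78 °C; aq. tartaric acid, 0 °C
Reagents that add atoms: water, O
Why: Partial reduction of a nitrile: one hydride adds to give the N-aluminio imine, which persists until hydrolysis and so cannot be over-reduced; the alkenyl iodide is inert at −78 °C.

Step 9
Reactants: 11; 18
Product: 20 (2R,3R,5S)-3-(TBS-oxy)-5-[(1S,4Z)-1-hydroxy-5-iodo-4-methylpent-4-en-1-yl]-5-methyl-2-(propan-2-yl)cyclopentan-1-one (C1–OH syn to the C10 methyl; side chain trans to isopropyl and OTBS), via lithium enolate 19 (not isolated)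
Conditions: LiBH(s-Bu)3 (1.05 equiv), THF, −78 °C; 18, −78 °C; aq. NH4Cl, −78 °C
Reagents that add atoms: none
Why: Reductive aldol reaction: conjugate hydride addition to the exocyclic enone makes the C10 methyl group and the tetrasubstituted C6=C10 lithium enolate regiospecifically, and addition to 18 through a Zimmerman–Traxler chair (ring enolate, aldehyde chain equatorial) should set C1–OH syn to the C10 methyl, the aldehyde coming to the enolate face anti to the cis isopropyl and silyloxy groups to set C10.

Step 10
Reactants: 20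
Product: 22 (1R,2R,3aS,4S,8aR)-2-(TBS-oxy)-3a,7-dimethyl-1-(propan-2-yl)-1,2,3,3a,4,5,6,8a-octahydroazulene-4,8a-diol (cis-fused; C6–OH, C10 methyl, C7 isopropyl and C8–OTBS all cis; C1–OH trans to the C10 methyl), via alkenylchromium 21 (not isolated)
Conditions: CrCl2 (6 equiv), NiCl2 (2 mol%), DMSO, rt to 50 °C
Reagents that add atoms: none
Why: Nozaki–Hiyama–Kishi reaction: zerovalent nickel inserts into the C5–I bond with retention, transmetalation gives the alkenyl derivative of trivalent chromium, and this adds 7-exo-trig to the C6 ketone from the face that carries the C10 tether, which makes the ring fusion cis (C6–OH cis to the C10 methyl) and tolerates the free C1 hydroxyl.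

Step 11
Reactants: 22
Product: 23 C1 methanesulfonate of 22 (C6–OH free)
Conditions: MsCl (1.2 equiv), Et3N, CH2Cl2, −20 °C
Reagents that add atoms: methanesulfonyl chloride, CS(=O)(=O)Cl
Why: Selective sulfonylation: the secondary C1 hydroxyl reacts with sulfene while the tertiary allylic C6 hydroxyl does not, and triethylamine is too weak a base to start the fragmentation.

Step 12
Reactants: 23
Product: 25 (2Z,6Z,9R,10R)-9-(TBS-oxy)-3,7-dimethyl-10-(propan-2-yl)cyclodeca-2,6-dien-1-one, via potassium alkoxide 24 (not isolated)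
Conditions: KOt-Bu (1.05 equiv), THF, −20 °C to 0 °C; pH 7 phosphate buffer
Reagents that add atoms: none
Why: Deprotonation of the tertiary C6 hydroxyl gives alkoxide 24, and in the cis-fused conformer that carries the mesylate pseudo-equatorial on the seven-membered ring an oxygen lone pair, the C6–C10 ring-fusion bond and the C1–O bond lie anti to one another, so the C6 carbonyl and the C1=C10 olefin form in a single concerted step while methanesulfonate departs. This is a Grob fragmentation of the kind used to open bicyclic 1,3-hydroxy sulfonates to medium-ring enones (decalin to cyclodecenone), applied here to a hydroazulene. No ring is closed: cutting the shared bond merges the five- and seven-membered rings into the ten-membered ring. No stereocentre is made, C7 and C8 pass through unchanged, and C6 and C10 become trigonal, so either facial isomer at C10 from step 9 would converge on 25. The selectivity that matters is the Z geometry of C1=C10, which follows stereospecifically from the C1/C10 relative configuration set in step 9: with the mesylate anti to C6–C10, C2 sits opposite the C10 methyl group and next to C9, so the ring arms C2 and C9 end on the same side of the new double bond (the C1 epimer would give E), while C4=C5 stays Z because it was held in the seven-membered ring. The neopentyl-type mesylate resists substitution and E2 loss, and one equivalent of base at low temperature with a buffered quench limits epimerisation at C7 and E1cB loss of the C8 silyloxy group from the β-silyloxy ketone that is released.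

Step 13
Reactants: 25
Product: 26 (2Z,6Z,9R,10R)-9-hydroxy-3,7-dimethyl-10-(propan-2-yl)cyclodeca-2,6-dien-1-one
Conditions: HF·pyridine, pyridine/THF, 0 °C to rt
Reagents that add atoms: none
Why: Silyl ether cleavage with buffered fluoride under weakly acidic conditions, which avoids the bases that would cause E1cB loss of the C8 oxygen or epimerise C7.

Step 14
Reactants: 26; 27 3,4,5-trimethoxybenzoyl chloride
Product: 28 (1R,3Z,7Z,10R)-3,7-dimethyl-9-oxo-10-(propan-2-yl)cyclodeca-3,7-dien-1-yl 3,4,5-trimethoxybenzoate
Conditions: pyridine, DMAP (cat.), CH2Cl2, 0 °C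
Reagents that add atoms: none
Why: Acylation with nucleophilic catalysis (acylpyridinium) of the secondary C8 hydroxyl; weak base and low temperature keep the β-acyloxy ketone from eliminating.

Step 15
Reactants: 28
Product: 29 (1R,3Z,7Z,9S,10S)-9-hydroxy-3,7-dimethyl-10-(propan-2-yl)cyclodeca-3,7-dien-1-yl 3,4,5-trimethoxybenzoate
Conditions: (S)-2-methyl-CBS-oxazaborolidine (0.5 equiv), catecholborane (1.5 equiv), toluene, −78 °C
Reagents that add atoms: none
Why: Corey–Bakshi–Shibata reduction: the oxazaborolidine binds the carbonyl lone pair anti to the alkenyl arm (taken as the larger group) and catecholborane delivers hydride to the face that gives the C6 alcohol syn to the C8 ester (reagent control), without hydroboration of the olefins at −78 °C.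

Step 16
Reactants: 29
Product: 30 (1(10)Z,4R,5S,6R,7S,8R)-4,5-epoxy-6-hydroxygermacr-1(10)-en-8-yl 3,4,5-trimethoxybenzoate (target)
Conditions: VO(acac)2 (5 mol%), t-BuOOH (1.5 equiv), CH2Cl2, 0 °C
Reagents that add atoms: tert-butyl hydroperoxide, CC(C)(C)OO
Why: Hydroxyl-directed epoxidation: the vanadate ester of C6–OH transfers oxygen only to the adjacent C4=C5 olefin, on the hydroxyl-bearing face of the conformer that keeps C6–H in the olefin plane to avoid allylic strain with C3, which gives the threo epoxy alcohol (C4 and C5) with the cis-epoxide geometry retained and leaves the remote C1=C10 olefin.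

**Compound list**

1 | (S)-4-(tert-butyldimethylsilyloxy)cyclopent-2-en-1-one | O=C1C=C[C@@H](O[Si](C)(C)C(C)(C)C)C1 | starting material
2 | lithium dienolate of 1 (cross-conjugated, C6=C7 and C9=C10) | [Li+].CC(C)(C)[Si](C)(C)O[C@@H]1C=CC([O-])=C1 | intermediate
3 | (4R,5R)-4-(TBS-oxy)-5-(2-hydroxypropan-2-yl)cyclopent-2-en-1-one | CC(C)(C)[Si](C)(C)O[C@@H]1C=CC(=O)[C@H]1C(C)(C)O | intermediate
4 | methanesulfonate of the tertiary hydroxyl of 3 | CC(C)(C)[Si](C)(C)O[C@@H]1C=CC(=O)[C@H]1C(C)(C)OS(C)(=O)=O | intermediate
5 | (R)-4-(TBS-oxy)-5-(propan-2-ylidene)cyclopent-2-en-1-one | CC(C)(C)[Si](C)(C)O[C@@H]1C=CC(=O)C1=C(C)C | intermediate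
6 | (R)-3-(TBS-oxy)-2-(propan-2-ylidene)cyclopentan-1-one | CC(C)(C)[Si](C)(C)O[C@@H]1CCC(=O)C1=C(C)C | intermediate
7 | (2R,3R)-3-(TBS-oxy)-2-(propan-2-yl)cyclopentan-1-one | CC(C)(C)[Si](C)(C)O[C@@H]1CCC(=O)[C@@H]1C(C)C | intermediate
8 | kinetic lithium enolate of 7 (C6=C10) | [Li+].CC(C)(C)[Si](C)(C)O[C@@H]1CC=C([O-])[C@@H]1C(C)C | intermediate
9 | (2R,3R)-5-[(dimethylamino)methyl]-3-(TBS-oxy)-2-(propan-2-yl)cyclopentan-1-one (C10 epimers) | CC(C)(C)[Si](C)(C)O[C@@H]1CC(CN(C)C)C(=O)[C@@H]1C(C)C | intermediate
10 | trimethylammonium iodide of 9 | CC(C)(C)[Si](C)(C)O[C@@H]1CC(C[N+](C)(C)C)C(=O)[C@@H]1C(C)C.[I-] | intermediate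
11 | (2R,3R)-3-(TBS-oxy)-5-methylidene-2-(propan-2-yl)cyclopentan-1-one | CC(C)(C)[Si](C)(C)O[C@@H]1CC(=C)C(=O)[C@@H]1C(C)C | intermediate
12 | propargyl alcohol | C#CCO | starting material
13 | 4-methyl-2,5-dihydro-1,2-oxamagnesole (chelated Z alkenylmagnesium alkoxide) | CC1=C[Mg]OC1 | intermediate
14 | (Z)-3-iodo-2-methylprop-2-en-1-ol | OC/C(C)=C\I | intermediate
15 | (Z)-3-bromo-1-iodo-2-methylprop-1-ene | BrC/C(C)=C\I | intermediate
16 | (Z)-5-iodo-4-methylpent-4-enenitrile | N#CCC/C(C)=C\I | intermediate
17 | N-(diisobutylaluminio) imine of 18 | CC(C)C[Al](CC(C)C)N=CCC/C(C)=C\I | intermediate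
18 | (Z)-5-iodo-4-methylpent-4-enal | O=CCC/C(C)=C\I | intermediate
19 | tetrasubstituted lithium enolate (C6=C10) of (2R,3R)-3-(TBS-oxy)-5-methyl-2-(propan-2-yl)cyclopentan-1-one | [Li+].CC(C)(C)[Si](C)(C)O[C@@H]1CC(C)=C([O-])[C@@H]1C(C)C | intermediate
20 | (2R,3R,5S)-3-(TBS-oxy)-5-[(1S,4Z)-1-hydroxy-5-iodo-4-methylpent-4-en-1-yl]-5-methyl-2-(propan-2-yl)cyclopentan-1-one | CC(C)(C)[Si](C)(C)O[C@@H]1C[C@@](C)([C@@H](O)CC/C(C)=C\I)C(=O)[C@@H]1C(C)C | intermediate
21 | alkenylchromium dichloride from 20 (C5–CrCl2 in place of C5–I) | CC(C)(C)[Si](C)(C)O[C@@H]1C[C@@](C)([C@@H](O)CC/C(C)=C\[Cr](Cl)Cl)C(=O)[C@@H]1C(C)C | intermediate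
22 | (1R,2R,3aS,4S,8aR)-2-(TBS-oxy)-3a,7-dimethyl-1-(propan-2-yl)-1,2,3,3a,4,5,6,8a-octahydroazulene-4,8a-diol | CC(C)(C)[Si](C)(C)O[C@@H]1C[C@@]2(C)[C@@H](O)CCC(C)=C[C@@]2(O)[C@@H]1C(C)C | intermediate
23 | C1 methanesulfonate of 22 | CC(C)(C)[Si](C)(C)O[C@@H]1C[C@@]2(C)[C@@H](OS(C)(=O)=O)CCC(C)=C[C@@]2(O)[C@@H]1C(C)C | intermediate
24 | potassium C6 alkoxide of 23 | [K+].CC(C)(C)[Si](C)(C)O[C@@H]1C[C@@]2(C)[C@@H](OS(C)(=O)=O)CCC(C)=C[C@@]2([O-])[C@@H]1C(C)C | intermediate
25 | (2Z,6Z,9R,10R)-9-(TBS-oxy)-3,7-dimethyl-10-(propan-2-yl)cyclodeca-2,6-dien-1-one | CC(C)(C)[Si](C)(C)O[C@@H]1C/C(C)=C\CC/C(C)=C\C(=O)[C@@H]1C(C)C | intermediate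
26 | (2Z,6Z,9R,10R)-9-hydroxy-3,7-dimethyl-10-(propan-2-yl)cyclodeca-2,6-dien-1-one | O[C@@H]1C/C(C)=C\CC/C(C)=C\C(=O)[C@@H]1C(C)C | intermediate
27 | 3,4,5-trimethoxybenzoyl chloride | COc1cc(C(Cl)=O)cc(OC)c1OC | starting material
28 | (1R,3Z,7Z,10R)-3,7-dimethyl-9-oxo-10-(propan-2-yl)cyclodeca-3,7-dien-1-yl 3,4,5-trimethoxybenzoate | COc1cc(C(=O)O[C@@H]2C/C(C)=C\CC/C(C)=C\C(=O)[C@@H]2C(C)C)cc(OC)c1OC | intermediate
29 | (1R,3Z,7Z,9S,10S)-9-hydroxy-3,7-dimethyl-10-(propan-2-yl)cyclodeca-3,7-dien-1-yl 3,4,5-trimethoxybenzoate | COc1cc(C(=O)O[C@@H]2C/C(C)=C\CC/C(C)=C\[C@H](O)[C@@H]2C(C)C)cc(OC)c1OC | intermediate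
30 | (1(10)Z,4R,5S,6R,7S,8R)-4,5-epoxy-6-hydroxygermacr-1(10)-en-8-yl 3,4,5-trimethoxybenzoate (CNP0260213.9) | COc1cc(C(=O)O[C@@H]2C/C(C)=C\CC[C@@]3(C)O[C@H]3[C@H](O)[C@@H]2C(C)C)cc(OC)c1OC | target

**Step count and risks**

Total step count: 16. Longest linear sequence: 12 steps (steps 1–4 and 9–16 from 1; equally steps 5–16 from 12).

Steps most likely to fail:

Step 12. The liberated β-silyloxy ketone stays for a time in a basic medium, so deprotonation at C7 may lead to epimerisation or to E1cB loss of the C8 silyloxy group, and a slow fragmentation would let E2 loss of the mesylate compete. The fallback sets out from 20. Mesylation of its only hydroxyl (MsCl, Et3N) should give keto mesylate F6, which cannot eliminate because C10 carries no hydrogen. Iodine–lithium exchange (t-BuLi, 2 equiv, THF/Et2O, −100 °C) then gives an alkenyllithium that closes onto the C6 ketone from the tether face, and the lithium alkoxide F7 so formed fragments on warming. Ring closure and ring opening thus run in one flask with no base left over (carbonyl addition followed by Grob fragmentation of a β-sulfonyloxy ketone), and the sequence comes back to the route at 25.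

Step 10. Addition of the alkenylchromium to a ketone flanked by the quaternary C10 and the isopropyl-bearing C7 may be slower than protonolysis or dimerisation of the organometallic. The fallback sets out from 11. A reductive aldol as in step 9, but with 4-methylpent-4-enal, should give aldol F4. Vinylmagnesium bromide with CeCl3 (organocerium reagents add to hindered, enolisable ketones) should add to the C6 ketone from the face of the side chain, away from the methyl, isopropyl and silyloxy groups, to give vinyl carbinol F5. Ring-closing metathesis with the second-generation Grubbs catalyst then forms C4=C5 in the seven-membered ring and comes back to the route at 22.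

Step 9. The aldol addition may run in part through an open or boat transition state, which erodes the syn relation of C1–OH and the C10 methyl; the C1 epimer would end as the E olefin in step 12. The fallback sets out from 11 and 18. The aldol is run without regard to C1, and the mixture of 20 and its C1 epimer F1 is taken through the ring closure of step 10 to 22 and its C1 epimer F2. Dess–Martin periodinane oxidises the secondary C1 hydroxyl of both to the single hydroxy ketone F3. Me4NBH(OAc)3 in MeCN/AcOH then delivers hydride from the C6 hydroxyl (Evans–Saksena reduction), which should place the new C1 hydroxyl trans to C6–OH, and the sequence comes back to the route at 22.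

**Further compounds**

F1 | step 9 | C1 epimer of aldol 20 | CC(C)(C)[Si](C)(C)O[C@@H]1C[C@@](C)([C@H](O)CC/C(C)=C\I)C(=O)[C@@H]1C(C)C
F2 | step 9 | C1 epimer of diol 22 | CC(C)(C)[Si](C)(C)O[C@@H]1C[C@@]2(C)[C@H](O)CCC(C)=C[C@@]2(O)[C@@H]1C(C)C
F3 | step 9 | cis-fused hydroxy ketone (C1 ketone, C6–OH) | CC(C)(C)[Si](C)(C)O[C@@H]1C[C@@]2(C)C(=O)CCC(C)=C[C@@]2(O)[C@@H]1C(C)C
F4 | step 10 | aldol of 11 with 4-methylpent-4-enal | CC(C)(C)[Si](C)(C)O[C@@H]1C[C@@](C)([C@@H](O)CCC(C)=C)C(=O)[C@@H]1C(C)C
F5 | step 10 | C6 vinyl carbinol of F4 | CC(C)(C)[Si](C)(C)O[C@@H]1C[C@@](C)([C@@H](O)CCC(C)=C)[C@@](O)(C=C)[C@@H]1C(C)C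
F6 | step 12 | C1 methanesulfonate of 20 (keto mesylate) | CC(C)(C)[Si](C)(C)O[C@@H]1C[C@@](C)([C@@H](OS(C)(=O)=O)CC/C(C)=C\I)C(=O)[C@@H]1C(C)C
F7 | step 12 | lithium C6 alkoxide of 23 | [Li+].CC(C)(C)[Si](C)(C)O[C@@H]1C[C@@]2(C)[C@@H](OS(C)(=O)=O)CCC(C)=C[C@@]2([O-])[C@@H]1C(C)C
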